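Which do you change for the next run if you want ring: the temperature, or the protic impurity? The answer hangs on where the impurity's charge stands against one level.

common to all: starting material 1.0 mM; protic impurity 0.500 mM; time 4.0 s

|  | temperature |
|---|---|
| Monday's | 100 °C |
| Wednesday's | 125 °C |

* which of these there is most of at the end, counted by the starting material in it, Monday's (ring / starting material / open dimer)
* which of these there is most of at the end, counted by the starting material in it, Wednesday's (ring / starting material / open dimer)
* amount of the one of these that there is most of at the end, in percent of the starting material charged, Monday's
* amount of the one of these that there is most of at the end, in percent of the starting material charged, Wednesday's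

- in percentages every species weighs as the starting material in it: one open dimer or idle adduct counts as two
- for ring the crystals and idle adduct are counted in
- a doubled species enters its step squared and goes two at a time
- as a solid, counted per litre of solution: crystals
- constants are those at 100 °C; use the activation energies and enthalpies for any other temperature
- in an amount of ring, one idle adduct counts as one ring

    starting material → ring (k1 = 0.17 s⁻¹, Ea1 = 104 kJ mol⁻¹)
    starting material + protic impurity → quenched substrate (k2 = 510 M⁻¹ s⁻¹, Ea2 = 56.0 kJ mol⁻¹)
    2 starting material → open dimer (k3 = 56 M⁻¹ s⁻¹, Ea3 = 60.0 kJ mol⁻¹)
    starting material + ring ⇌ idle adduct, settled at all times (K4 = 29000 M⁻¹, ΔH4 = −15.0 kJ mol⁻¹)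
    crystals ⇌ ring, rate k5*(cs5 - [ring]) while solid is left; crystals form when [ring] > cs5 (cs5 = 0.053 mM, k5 = 11 s⁻¹)
    (constants at 100 °C)

Starting material closes to ring with 0.17 s⁻¹, or it meets protic impurity and becomes quenched substrate with 510 M⁻¹ s⁻¹. Each step takes one starting material, so [starting material] cancels from the ratio of their rates, however much the idle adduct holds. Divide the first constant by the second and you get 0.333 mM, the crossing level: the [protic impurity] at which the two steps run evenly, the zero of this scale, and the rate ratio (a selectivity factor) is this level over [protic impurity].

Monday's charge of 0.500 mM stands above the level, so the quench starts ahead. In Wednesday's flask the ring-to-quench rate ratio just after the start is 1.8, which puts the level at 0.881 mM, above the same charge, as you expect with 104 kJ mol⁻¹ for ring closure against 56.0 kJ mol⁻¹ for the quench.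

Each quench also spends one impurity, so the ratio improves as the run goes on, and integrating gives a rule: the share of impurity left is e raised to minus the ring made, bound and crystalline forms counted, over the crossing level. If ring and quenched substrate took the charge between them, my reckoning puts ring near 0.595 mM on Monday's and 0.722 mM on Wednesday's, with open dimer coming off both.

That is as far as I go by hand. On Monday's the half-life by ring closure alone, 4.1 s, is longer than the run, and the constant of the idle adduct times [starting material] at the start is 29, so I expect Monday's to stop well under its ceiling. I would run hot and then cut the impurity.

The forecast named ring on Monday's at 48 % (range 44 % to 52 %) and ring on Wednesday's at 66 % (range 62 % to 70 %), holding that “the ring formed is mostly tied up as idle adduct” on Monday's.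

On Monday's the flask gives ring at 26.9 %, and on Wednesday's it gives ring at 64.8 %.

Monday's ring falls short  of the forecast through the length of the run, with the loss of starting material to quenched substrate as a part of it: from 26.9 % at the stop, Monday's flask reaches 49.7 % when left ten times as long, and 34.0 % at the stop with that loss taken away. The forecast's number is the one completion gives. At Monday's stop the crossing level turns 26.9 % of ring into 44.6 % of the impurity left. Wednesday's flask with 0.20 mM of impurity reaches 75.9 % of ring, which by its level leaves 42.3 % of that impurity, so the quench took 11.5 % of the starting material charged.

Its constants are invented; the run is a simulation.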